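Ring C is opened at three bonds, O1–C8a, C4–C4a and O1–C2, which one cascade forms. The step exploits ring A, where C4a bears the C4 carbonyl between O1-bearing C8a and oxygenated C5: 3,5-bis(benzyloxy)benzyne takes an oxygen nucleophile at C8a and the acyl group at C4a. The aryne inserts into the carboxyl C–O bond of a 2,3-diarylacrylic acid, and the phenoxide set free closes ring C by oxa-Michael addition. This acid holds C2, C3, C4, ring B and benzylated (S)-naringenin (rings D, F, E) joined at C8''. The 2R series is then separated, C3 is set cis by kinetic protonation and seven benzyl ethers are cleaved.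

Key step: step 9

Labels: rings A, C (O1, C2, C3, C4, C4a, C8a) and B are the benzo ring, pyranone and catechol ring of the catechol-bearing flavanone. Rings D, F and E are the benzo ring, pyranone and phenol ring of the naringenin half (doubly primed atoms). C3 is bonded to C8''.

Remark on structure: the protected cascade product carries seven benzyl ethers (three on the naringenin half, two on ring A, two on ring B), so the last step removes seven benzyl groups.

Remark on configuration: in a 3-aryl flavanone (2R,3R) is the 2,3-cis arrangement, the less stable one. C3 is therefore fixed late by kinetic protonation and is not exposed to base afterwards.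

Remark on ring F: carbonate-mediated exhaustive benzylation opens ring F to the chalcone, and any enolate at C3'' endangers C2''. The acid is therefore built by near-neutral benzylation, iodination and cross-coupling, and no enolate-forming base is used on the protected flavanone before or after the key step.

Remark on C2: the cascade cannot control C2, so both C2 series are formed. Only the 2R series is carried on, and the 2S series is removed by chromatography after step 10.

Assumption: 3,5-bis(benzyloxy)phenol, (S)-naringenin of high enantiomeric purity, 3,4-bis(benzyloxy)benzaldehyde and tert-butyl (triphenylphosphoranylidene)acetate are bought. Phloroglucinol and benzyl bromide would give the first in one further step.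

Step 1
Reactants: 1 3,5-bis(benzyloxy)phenol
Product: 2 2-bromo-3,5-bis(benzyloxy)phenol
Conditions: NBS (1.0 equiv), CH2Cl2, −78 °C to 0 °C
Reagents that add atoms: N-bromosuccinimide, O=C1CCC(=O)N1Br
Why: Electrophilic aromatic bromination of the phloroglucinol diether should occur mainly at C2, ortho to the free hydroxyl, because the alternative C4 lies between two benzyloxy groups, and the minor C4 bromide is removed by chromatography.

Step 2
Reactants: 2 2-bromo-3,5-bis(benzyloxy)phenol
Product: 5 3,5-bis(benzyloxy)-2-(trimethylsilyl)phenyl trifluoromethanesulfonate, via aryl trimethylsilyl ether 3 (not isolated), via lithium 2-silylphenoxide 4 (not isolated)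
Conditions: (Me3Si)2NH, THF, 65 °C, then evaporation; n-BuLi, THF, −78 °C; Tf2O, −78 °C to rt
Reagents that add atoms: hexamethyldisilazane, C[Si](C)(C)N[Si](C)(C)C; trifluoromethanesulfonic anhydride, O=S(=O)(OS(=O)(=O)C(F)(F)F)C(F)(F)F
Why: O-Silylation, bromine–lithium exchange and the 1,3-shift of silicon from oxygen to carbon (retro-Brook rearrangement) deliver the lithium phenoxide, which is triflated in the same flask, the standard route to 2-silylaryl triflates as aryne precursors.

Step 3
Reactants: 6 (S)-naringenin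
Product: 7 (2S)-5,7-bis(benzyloxy)-2-[4-(benzyloxy)phenyl]chroman-4-one
Conditions: BnBr (6 equiv), Ag2O (4 equiv), DMF, rt, dark
Reagents that add atoms: benzyl bromide, BrCc1ccccc1
Why: Silver oxide mediated O-alkylation (Purdie–Kuhn conditions) benzylates all three phenols, the chelated 5''-hydroxyl last, in a medium too weakly basic to open ring F to the chalcone, so C2'' keeps its S configuration.

Step 4
Reactants: 7 (2S)-5,7-bis(benzyloxy)-2-[4-(benzyloxy)phenyl]chroman-4-one
Product: 8 (2S)-5,7-bis(benzyloxy)-2-[4-(benzyloxy)phenyl]-8-iodochroman-4-one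
Conditions: NIS (1.05 equiv), TFA (10 mol %), MeCN, 0 °C to rt
Reagents that add atoms: N-iodosuccinimide, O=C1CCC(=O)N1I
Why: Electrophilic aromatic iodination should take C8'' of ring D, the most electron-rich ring, because the 5''-benzyloxy group turns its benzyl group towards C6'' to avoid the peri carbonyl group.

Step 5
Reactants: 8 (2S)-5,7-bis(benzyloxy)-2-[4-(benzyloxy)phenyl]-8-iodochroman-4-one
Product: 9 (2S)-5,7-bis(benzyloxy)-2-[4-(benzyloxy)phenyl]-8-(4,4,5,5-tetramethyl-1,3,2-dioxaborolan-2-yl)chroman-4-one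
Conditions: B2pin2 (1.5 equiv), PdCl2(dppf) (5 mol %), KOAc (3 equiv), 1,4-dioxane, 85 °C
Reagents that add atoms: bis(pinacolato)diboron, CC1(C)OB(OC1(C)C)B1OC(C)(C)C(C)(C)O1
Why: Miyaura borylation of the aryl iodide uses only the weak base KOAc, which should not enolise ring F.

Step 6
Reactants: 10 3,4-bis(benzyloxy)benzaldehyde; 11 tert-butyl (triphenylphosphoranylidene)acetate
Product: 13 tert-butyl (Z)-2-bromo-3-[3,4-bis(benzyloxy)phenyl]acrylate, via bromo ylide 12 (not isolated)
Conditions: 11, NBS, CH2Cl2, −20 °C; then 10, −20 °C to rt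
Reagents that add atoms: N-bromosuccinimide, O=C1CCC(=O)N1Br
Why: The stabilised ylide is brominated at carbon and the resulting bromo ylide undergoes Wittig olefination with the aldehyde, which as usual places the ester trans to the aryl group and so gives the Z bromoalkene.

Step 7
Reactants: 9 (2S)-8-boryl flavanone; 13 tert-butyl (Z)-2-bromo-3-[3,4-bis(benzyloxy)phenyl]acrylate
Product: 14 tert-butyl (E)-3-[3,4-bis(benzyloxy)phenyl]-2-{(2S)-5,7-bis(benzyloxy)-2-[4-(benzyloxy)phenyl]-4-oxochroman-8-yl}acrylate
Conditions: Pd(OAc)2 (5 mol %), SPhos (10 mol %), K3PO4 (2 equiv), toluene/H2O (10:1), 60 °C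
Reagents that add atoms: none
Why: Suzuki–Miyaura coupling proceeds with retention of alkene geometry, and the dialkylbiarylphosphine ligand is the established answer to arylboron partners with two ortho oxygen substituents and to trisubstituted bromoalkenes.

Step 8
Reactants: 14 tert-butyl (E)-2,3-diarylacrylate
Product: 15 (E)-3-[3,4-bis(benzyloxy)phenyl]-2-{(2S)-5,7-bis(benzyloxy)-2-[4-(benzyloxy)phenyl]-4-oxochroman-8-yl}acrylic acid
Conditions: TFA/CH2Cl2 (1:4), anisole (10 equiv), 0 °C
Reagents that add atoms: none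
Why: Acidolysis of the tert-butyl ester by loss of isobutene frees the acid without any base, and aryl benzyl ethers should survive brief exposure to cold dilute TFA with anisole as cation scavenger.

Step 9
Reactants: 15 (E)-2,3-diarylacrylic acid; 5 3,5-bis(benzyloxy)-2-(trimethylsilyl)phenyl trifluoromethanesulfonate
Product: 20 5,7-bis(benzyloxy)-2-[3,4-bis(benzyloxy)phenyl]-3-{(2S)-5,7-bis(benzyloxy)-2-[4-(benzyloxy)phenyl]-4-oxochroman-8-yl}chroman-4-one (heptabenzyl ether; 2''S; mixture at C2 and C3), via cesium carboxylate 16 (not isolated), via 3,5-bis(benzyloxy)benzyne 17 (not isolated), via aryl carbanion ester 18 (not isolated), via cesium phenoxide enone 19 (not isolated)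
Conditions: 5 (1.3 equiv), CsF (4 equiv), THF, sealed tube, 110 °C
Reagents that add atoms: none
Why: Fluoride removes the silyl group of 5 and triflate leaves, giving aryne 17, and the carboxylate oxygen of 16 adds to the aryne carbon remote from the flanking benzyloxy group (future C8a, bond C8a–O1), because the carbanion that develops at the other carbon (future C4a) is stabilised by that adjacent oxygen. Carbanion 18 attacks its own ester carbonyl through a four-membered transition state (bond C4–C4a, an anionic Fries-type acyl shift), and phenoxide 19 closes ring C by 6-endo-trig oxa-Michael addition to C2 (bond O1–C2), the enolate taking its C3 proton from the bifluoride formed from the acid proton. The closest known reaction is the fluoride-mediated insertion of arynes into the C–O bond of carboxylic acids, which with cinnamic and other acrylic acids runs on to chroman-4-ones, so the 2,3-diarylacrylic acid is a new and more hindered member of a known substrate class. C2 and C3 arise without control, C3 equilibrating under the conditions, so 20 is expected as a mixture of the two C2 series in which the diequatorial 2,3-trans isomers dominate, while C2'' is not involved. The step needs regioselective addition to the aryne, which the 3-benzyloxy group secures, and acyl transfer faster than protonation of 18, which the aprotic medium and the neighbouring carbonyl group secure; only a small excess of 5 is used to limit O-arylation of 19.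

Step 10
Reactants: 20 heptabenzyl ether (mixture at C2 and C3)
Product: 22 (2R,3R)-5,7-bis(benzyloxy)-2-[3,4-bis(benzyloxy)phenyl]-3-{(2S)-5,7-bis(benzyloxy)-2-[4-(benzyloxy)phenyl]-4-oxochroman-8-yl}chroman-4-one (2,3-cis), via bis(silyl enol ether) 21 (not isolated)
Conditions: TMSOTf (3 equiv), Et3N (5 equiv), CH2Cl2, −78 °C to 0 °C; hexane, filtration, evaporation; TFA (4 equiv), CH2Cl2, −78 °C; pH 7 buffer; silica gel chromatography (preparative HPLC if needed) to remove the (2S,3S,2''S) cis diastereomer
Reagents that add atoms: none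
Why: Soft enolisation with TMSOTf and Et3N turns both ketones into silyl enol ethers without a free enolate, so neither pyranone ring can open and C3 is erased while C2 and C2'' are kept, and protodesilylation then protonates C3 kinetically on the face opposite the C2 aryl group, which is pseudoaxial to avoid the C3 aryl group, to give the less stable 2,3-cis ketone in each C2 series, 22 (C3 R) arising from the 2R series while the 2S series gives the (2S,3S,2''S) cis diastereomer, which is separated and not carried on.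

Step 11
Reactants: 22 (2R,3R,2''S)-heptabenzyl ether
Product: 23 (2R,3R)-2-(3,4-dihydroxyphenyl)-5,7-dihydroxy-3-[(2S)-5,7-dihydroxy-2-(4-hydroxyphenyl)-4-oxochroman-8-yl]chroman-4-one
Conditions: H2 (1 atm), Pd/C (10 wt %), THF/EtOAc (1:1), rt
Reagents that add atoms: none
Why: Hydrogenolysis over palladium cleaves the seven aryl benzyl ethers under neutral conditions at room temperature, which should spare both ketones, the benzylic C2–O1 and C2''–O1'' bonds and the epimerisable cis C3 centre.

Compound list
1 | 3,5-bis(benzyloxy)phenol | Oc1cc(OCc2ccccc2)cc(OCc2ccccc2)c1 | starting material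
2 | 2-bromo-3,5-bis(benzyloxy)phenol | Oc1cc(OCc2ccccc2)cc(OCc2ccccc2)c1Br | intermediate
3 | [2-bromo-3,5-bis(benzyloxy)phenoxy]trimethylsilane | C[Si](C)(C)Oc1cc(OCc2ccccc2)cc(OCc2ccccc2)c1Br | intermediate
4 | lithium 3,5-bis(benzyloxy)-2-(trimethylsilyl)phenoxide | [Li+].[O-]c1cc(OCc2ccccc2)cc(OCc2ccccc2)c1[Si](C)(C)C | intermediate
5 | 3,5-bis(benzyloxy)-2-(trimethylsilyl)phenyl trifluoromethanesulfonate | C[Si](C)(C)c1c(OS(=O)(=O)C(F)(F)F)cc(OCc2ccccc2)cc1OCc1ccccc1 | intermediate
6 | (S)-naringenin, (2S)-5,7-dihydroxy-2-(4-hydroxyphenyl)chroman-4-one | O=C1C[C@@H](c2ccc(O)cc2)Oc2cc(O)cc(O)c12 | starting material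
7 | (2S)-5,7-bis(benzyloxy)-2-[4-(benzyloxy)phenyl]chroman-4-one | O=C1C[C@@H](c2ccc(OCc3ccccc3)cc2)Oc2cc(OCc3ccccc3)cc(OCc3ccccc3)c12 | intermediate
8 | (2S)-5,7-bis(benzyloxy)-2-[4-(benzyloxy)phenyl]-8-iodochroman-4-one | O=C1C[C@@H](c2ccc(OCc3ccccc3)cc2)Oc2c1c(OCc1ccccc1)cc(OCc1ccccc1)c2I | intermediate
9 | (2S)-5,7-bis(benzyloxy)-2-[4-(benzyloxy)phenyl]-8-(4,4,5,5-tetramethyl-1,3,2-dioxaborolan-2-yl)chroman-4-one | O=C1C[C@@H](c2ccc(OCc3ccccc3)cc2)Oc2c1c(OCc1ccccc1)cc(OCc1ccccc1)c2B1OC(C)(C)C(C)(C)O1 | intermediate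
10 | 3,4-bis(benzyloxy)benzaldehyde | O=Cc1ccc(OCc2ccccc2)c(OCc2ccccc2)c1 | starting material
11 | tert-butyl (triphenylphosphoranylidene)acetate | CC(C)(C)OC(=O)C=P(c1ccccc1)(c1ccccc1)c1ccccc1 | starting material
12 | tert-butyl bromo(triphenylphosphoranylidene)acetate | CC(C)(C)OC(=O)C(Br)=P(c1ccccc1)(c1ccccc1)c1ccccc1 | intermediate
13 | tert-butyl (Z)-2-bromo-3-[3,4-bis(benzyloxy)phenyl]acrylate | CC(C)(C)OC(=O)/C(Br)=C/c1ccc(OCc2ccccc2)c(OCc2ccccc2)c1 | intermediate
14 | tert-butyl (E)-3-[3,4-bis(benzyloxy)phenyl]-2-{(2S)-5,7-bis(benzyloxy)-2-[4-(benzyloxy)phenyl]-4-oxochroman-8-yl}acrylate | O=C1C[C@@H](c2ccc(OCc3ccccc3)cc2)Oc2c1c(OCc1ccccc1)cc(OCc1ccccc1)c2/C(=C\c1ccc(OCc2ccccc2)c(OCc2ccccc2)c1)C(=O)OC(C)(C)C | intermediate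
15 | (E)-3-[3,4-bis(benzyloxy)phenyl]-2-{(2S)-5,7-bis(benzyloxy)-2-[4-(benzyloxy)phenyl]-4-oxochroman-8-yl}acrylic acid | O=C1C[C@@H](c2ccc(OCc3ccccc3)cc2)Oc2c1c(OCc1ccccc1)cc(OCc1ccccc1)c2/C(=C\c1ccc(OCc2ccccc2)c(OCc2ccccc2)c1)C(=O)O | intermediate
16 | cesium salt of acid 15 | O=C1C[C@@H](c2ccc(OCc3ccccc3)cc2)Oc2c1c(OCc1ccccc1)cc(OCc1ccccc1)c2/C(=C\c1ccc(OCc2ccccc2)c(OCc2ccccc2)c1)C(=O)[O-].[Cs+] | intermediate
17 | 3,5-bis(benzyloxy)benzyne (1,2-didehydro-3,5-bis(benzyloxy)benzene) | C1#CC(OCc2ccccc2)=CC(OCc2ccccc2)=C1 | intermediate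
18 | 3,5-bis(benzyloxy)phenyl ester of 15 as the cesium carbanion at the ring carbon between the ester oxygen and the flanking benzyloxy group | O=C1C[C@@H](c2ccc(OCc3ccccc3)cc2)Oc2c1c(OCc1ccccc1)cc(OCc1ccccc1)c2/C(=C\c1ccc(OCc2ccccc2)c(OCc2ccccc2)c1)C(=O)Oc1cc(OCc2ccccc2)cc(OCc2ccccc2)[c-]1.[Cs+] | intermediate
19 | cesium 3,5-bis(benzyloxy)-2-[(E)-3-[3,4-bis(benzyloxy)phenyl]-2-{(2S)-5,7-bis(benzyloxy)-2-[4-(benzyloxy)phenyl]-4-oxochroman-8-yl}acryloyl]phenoxide | O=C1C[C@@H](c2ccc(OCc3ccccc3)cc2)Oc2c1c(OCc1ccccc1)cc(OCc1ccccc1)c2/C(=C\c1ccc(OCc2ccccc2)c(OCc2ccccc2)c1)C(=O)c1c([O-])cc(OCc2ccccc2)cc1OCc1ccccc1.[Cs+] | intermediate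
20 | 5,7-bis(benzyloxy)-2-[3,4-bis(benzyloxy)phenyl]-3-{(2S)-5,7-bis(benzyloxy)-2-[4-(benzyloxy)phenyl]-4-oxochroman-8-yl}chroman-4-one, heptabenzyl ether, mixture of isomers at C2 and C3 | O=C1C[C@@H](c2ccc(OCc3ccccc3)cc2)Oc2c1c(OCc1ccccc1)cc(OCc1ccccc1)c2C1C(=O)c2c(OCc3ccccc3)cc(OCc3ccccc3)cc2OC1c1ccc(OCc2ccccc2)c(OCc2ccccc2)c1 | intermediate
21 | bis(trimethylsilyl enol ether) of 20 (C3=C4 and C3''=C4'' enol ethers, both C2 epimers, 2''S; in the series leading to 22 the C2 descriptor reads S because C3 now outranks the aryl group, the arrangement in space being unchanged) | C[Si](C)(C)OC1=C[C@@H](c2ccc(OCc3ccccc3)cc2)Oc2c1c(OCc1ccccc1)cc(OCc1ccccc1)c2C1=C(O[Si](C)(C)C)c2c(OCc3ccccc3)cc(OCc3ccccc3)cc2OC1c1ccc(OCc2ccccc2)c(OCc2ccccc2)c1 | intermediate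
22 | (2R,3R)-5,7-bis(benzyloxy)-2-[3,4-bis(benzyloxy)phenyl]-3-{(2S)-5,7-bis(benzyloxy)-2-[4-(benzyloxy)phenyl]-4-oxochroman-8-yl}chroman-4-one (2,3-cis) | O=C1C[C@@H](c2ccc(OCc3ccccc3)cc2)Oc2c1c(OCc1ccccc1)cc(OCc1ccccc1)c2[C@H]1C(=O)c2c(OCc3ccccc3)cc(OCc3ccccc3)cc2O[C@H]1c1ccc(OCc2ccccc2)c(OCc2ccccc2)c1 | intermediate
23 | (2R,3R)-2-(3,4-dihydroxyphenyl)-5,7-dihydroxy-3-[(2S)-5,7-dihydroxy-2-(4-hydroxyphenyl)-4-oxochroman-8-yl]chroman-4-one | O=C1C[C@@H](c2ccc(O)cc2)Oc2c1c(O)cc(O)c2[C@H]1C(=O)c2c(O)cc(O)cc2O[C@H]1c1ccc(O)c(O)c1 | target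

Total step count: 11. Longest linear sequence: 8 steps (steps 3, 4, 5, 7, 8, 9, 10, 11).

Steps most likely to fail

Step 9. The aryl carbanion may be protonated before the acyl shift, the phenoxide may be O-arylated by a second aryne before the hindered ring closure, and hot fluoride may enolise ring F and erode C2''. The fallback sets out from 15 and 2 and avoids the aryne. Carbodiimide esterification (EDC·HCl, DMAP, CH2Cl2) should give the 2-bromo-3,5-bis(benzyloxy)phenyl ester F1. Treatment with n-BuLi in THF at −100 °C then effects bromine–lithium exchange, which should outpace addition to the hindered, electron-rich ring F ketone and generates the same ortho carbanion directly. The anionic Fries shift triggered by halogen–metal exchange, oxa-Michael closure on warming and an AcOH quench bring the material back to the route at 20.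

Step 10. Enolisation of the hindered ring C ketone may stay incomplete, the protonation may show poor facial selectivity, the cis ketone may epimerise to trans on silica, and the two cis diastereomers may co-elute. The fallback sets out from 21 and replaces substrate control by reagent control. Protonation is carried out with a chiral Lewis acid-assisted Brønsted acid (catalytic SnCl4 and one enantiomer of BINOL monomethyl ether, 2,6-dimethylphenol as stoichiometric proton donor, toluene, −78 °C), a known method for silyl enol ethers of 2-aryl cycloalkanones. The reagent delivers the proton to the same absolute face of C3 in both C2 series, so the 2R series should give cis 22 while the 2S series gives the (2S,3R,2''S) trans heptabenzyl ether F2. A cis/trans pair should part far more readily than two cis isomers, and the route is rejoined at 22. The ligand enantiomer is chosen by experiment.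

Step 7. Transmetalation of the doubly ortho-oxygenated arylboron reagent may be slow, and protodeboronation may compete. The fallback sets out from 13 and 8 and reverses the polarity, bypassing 9. Stannylation of 13 with Me3SnSnMe3 and Pd(PPh3)4 (toluene, 90 °C) should give tert-butyl (Z)-3-[3,4-bis(benzyloxy)phenyl]-2-(trimethylstannyl)acrylate F3. Stille coupling of this stannane with iodide 8 (Pd(PPh3)4, CuI, CsF, DMF, 45 °C) proceeds with retention and returns to the route at 14.

Further compounds
F1 | step 9 | 2-bromo-3,5-bis(benzyloxy)phenyl (E)-3-[3,4-bis(benzyloxy)phenyl]-2-{(2S)-5,7-bis(benzyloxy)-2-[4-(benzyloxy)phenyl]-4-oxochroman-8-yl}acrylate | O=C1C[C@@H](c2ccc(OCc3ccccc3)cc2)Oc2c1c(OCc1ccccc1)cc(OCc1ccccc1)c2/C(=C\c1ccc(OCc2ccccc2)c(OCc2ccccc2)c1)C(=O)Oc1cc(OCc2ccccc2)cc(OCc2ccccc2)c1Br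
F2 | step 10 | (2S,3R)-5,7-bis(benzyloxy)-2-[3,4-bis(benzyloxy)phenyl]-3-{(2S)-5,7-bis(benzyloxy)-2-[4-(benzyloxy)phenyl]-4-oxochroman-8-yl}chroman-4-one (2,3-trans) | O=C1C[C@@H](c2ccc(OCc3ccccc3)cc2)Oc2c1c(OCc1ccccc1)cc(OCc1ccccc1)c2[C@H]1C(=O)c2c(OCc3ccccc3)cc(OCc3ccccc3)cc2O[C@@H]1c1ccc(OCc2ccccc2)c(OCc2ccccc2)c1
F3 | step 7 | tert-butyl (Z)-3-[3,4-bis(benzyloxy)phenyl]-2-(trimethylstannyl)acrylate | CC(C)(C)OC(=O)/C(=C/c1ccc(OCc2ccccc2)c(OCc2ccccc2)c1)[Sn](C)(C)C
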